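**Retrosynthetic overview**
1. Both aryl–CH2 units come from one building block: p-cresol (1) → 2 → 3 → 4 → silyl-protected vanillyl bromide 5.
2. C9–C8–C8'–C9' and all three aliphatic oxygens come from (R)-3-hydroxy-γ-butyrolactone (6). Disconnection C7–C8: trans-selective dianion alkylation of 6 with 5 gives 7 (C8 set by the C8' carbinol).
3. Key disconnection C7'–C8': the α-hydroxy radical at the carbinol carbon of 7 (made by hydrogen-atom transfer) adds to a transient p-quinone methide released in the same pot from a second portion of 5, anti to the C8 benzyl, giving tertiary alcohol 8 (C8' re-set by C8).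
4. Last disconnection, lactone C–O: LiAlH4 opens 8 to the triol 9.
5. Rings: none is built. The γ-lactone of 6 is carried through and opened in the last step.

Assumption: the SMILES is read as (2S,3S)-2,3-bis[(4-hydroxy-3-methoxyphenyl)methyl]butane-1,2,4-triol; lignan locants are used, with C8' the carbinol carbon. This route has not been run; the key step is a proposed method.

**Step 1**
Reactants: 1, p-cresol (4-methylphenol)
Product: 2, 2-bromo-4-methylphenol
Conditions: Br2 (1.0 equiv), CH2Cl2, 0 °C
Reagents that add atoms: bromine, BrBr
Why: Electrophilic aromatic bromination; the para position is blocked, so OH directs one bromine ortho.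

**Step 2**
Reactants: 2, 2-bromo-4-methylphenol
Product: 3, 2-methoxy-4-methylphenol (creosol)
Conditions: NaOMe (4 equiv), CuBr (10 mol %), DMF–MeOH, 110 °C; H3O+ work-up
Reagents that add atoms: sodium methoxide, [Na+].[O-]C
Why: Copper-catalysed Ullmann-type methoxylation of the aryl bromide; the phenol is carried as its sodium salt.

**Step 3**
Reactants: 3, creosol
Product: 4, tert-butyl(2-methoxy-4-methylphenoxy)dimethylsilane
Conditions: TBSCl, imidazole, DMF, rt
Reagents that add atoms: tert-butyldimethylsilyl chloride, CC(C)(C)[Si](C)(C)Cl
Why: Standard phenol silylation; TBS survives LDA in step 5 and is the fluoride trigger in step 6.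

**Step 4**
Reactants: 4, TBS ether of creosol
Product: 5, [4-(bromomethyl)-2-methoxyphenoxy](tert-butyl)dimethylsilane
Conditions: NBS (1.05 equiv), AIBN (5 mol %), K2CO3, PhCF3, 80 °C, hν
Reagents that add atoms: N-bromosuccinimide, O=C1CCC(=O)N1Br
Why: Wohl–Ziegler radical benzylic bromination; a non-polar, acid-free medium with low Br2 concentration favours CH3 abstraction over ring bromination.

**Step 5**
Reactants: 6, (R)-3-hydroxy-γ-butyrolactone [(4R)-4-hydroxyoxolan-2-one]; 5, benzylic bromide
Product: 7, (3R,4R)-3-{[4-(tert-butyldimethylsilyloxy)-3-methoxyphenyl]methyl}-4-hydroxyoxolan-2-one (3,4-trans)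
Conditions: LDA (2.1 equiv), THF–DMPU, −78 °C; then 5, −78 → −40 °C; AcOH quench
Reagents that add atoms: none
Why: Fráter–Seebach-type alkylation of the alkoxide–enolate dianion; 5 attacks the enolate face anti to the C4–OLi group, giving the trans (3R) product with C4 untouched, and the alkoxide suppresses β-elimination.

**Step 6 (key step)**
Reactants: 7, mono-benzyl hydroxylactone; 5, benzylic bromide (2.5 equiv, second use)
Product: 8, (3R,4S)-4-hydroxy-3,4-bis[(4-hydroxy-3-methoxyphenyl)methyl]oxolan-2-one (benzyl groups trans, OH cis to the C3 benzyl)
Conditions: 5 + quinuclidine (2.6 equiv), MeCN, rt, 30 min; then 7, Ir[dF(CF3)ppy]2(dtbbpy)PF6 (2 mol %), Bu4NH2PO4 (25 mol %), TBAF·AcOH (4 equiv, syringe pump), MeCN, blue LEDs, 25 °C; then TBAF (1 equiv), rt, 30 min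
Reagents that add atoms: none
Why: Proposed new method: photoredox hydrogen-atom-transfer C–H benzylation of a secondary alcohol, reasoned as follows.
- Acceptor release: quinuclidine stores 5 as its benzylammonium salt. Slow fluoride desilylation triggers 1,6-elimination to the transient, non-isolated p-quinone methide 2-methoxy-4-methylidenecyclohexa-2,5-dien-1-one and returns quinuclidine.
- Hydrogen-atom transfer: the quinuclidine radical cation (from Ir* oxidation) abstracts the hydridic, phosphate-hydrogen-bonded C4–H of 7 in preference to benzylic, α-acyl and α-acyloxy C–H.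
- C–C bond and stereochemistry: the nucleophilic tertiary α-hydroxy radical adds to the electrophilic exocyclic CH2 of the quinone methide on the face anti to the C3 benzyl. The new benzyl is therefore trans and C4 becomes S.
- Turnover: Ir(II) reduces the resulting phenoxyl radical, closing a redox-neutral cycle. The excess fluoride removes the aryl TBS group carried in from 7.
- Closest known chemistry: photoredox hydrogen-atom-transfer α-hydroxy C–H alkylation of alcohols with Michael acceptors (Giese type), and radical 1,6-addition to p-quinone methides.

**Step 7**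
Reactants: 8, dibenzyl hydroxylactone
Product: 9, (−)-carinol, (2S,3S)-2,3-bis[(4-hydroxy-3-methoxyphenyl)methyl]butane-1,2,4-triol
Conditions: LiAlH4 (6 equiv), THF, 0 → 50 °C; Rochelle salt work-up
Reagents that add atoms: none
Why: Hydride reduction of the γ-lactone to the 1,4-diol (C=O becomes C9H2OH, the ring oxygen stays on C9'); no stereocentre is touched, the lactone C3 descriptor changes from R to S only because the CIP priorities change, and lactone C4 (S) becomes triol C2 (S).

**Compound list**
1 | p-cresol | Cc1ccc(O)cc1 | starting material
2 | 2-bromo-4-methylphenol | Cc1ccc(O)c(Br)c1 | intermediate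
3 | 2-methoxy-4-methylphenol (creosol) | COc1cc(C)ccc1O | intermediate
4 | tert-butyl(2-methoxy-4-methylphenoxy)dimethylsilane | COc1cc(C)ccc1O[Si](C)(C)C(C)(C)C | intermediate
5 | [4-(bromomethyl)-2-methoxyphenoxy](tert-butyl)dimethylsilane | COc1cc(CBr)ccc1O[Si](C)(C)C(C)(C)C | intermediate
6 | (R)-3-hydroxy-γ-butyrolactone | O=C1C[C@@H](O)CO1 | starting material
7 | (3R,4R)-3-{[4-(TBSO)-3-methoxyphenyl]methyl}-4-hydroxyoxolan-2-one | O=C1OC[C@H](O)[C@H]1Cc1ccc(O[Si](C)(C)C(C)(C)C)c(OC)c1 | intermediate
8 | (3R,4S)-4-hydroxy-3,4-bis[(4-hydroxy-3-methoxyphenyl)methyl]oxolan-2-one | O=C1OC[C@](O)(Cc2ccc(O)c(OC)c2)[C@H]1Cc1ccc(O)c(OC)c1 | intermediate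
9 | (−)-carinol | COc1cc(C[C@@H](CO)[C@](O)(CO)Cc2ccc(O)c(OC)c2)ccc1O | target

**Totals**
Total step count: 7.
Longest linear sequence: 7 steps (1 → 2 → 3 → 4 → 5 → 7 → 8 → 9; 6 enters at step 5 and 5 is used again in step 6).

**Three steps most likely to fail**
1. Step 6. Risks:
   - oligomerisation of the unsubstituted quinone methide;
   - O-benzylation of the alcohol;
   - electron transfer from the α-hydroxy radical to the quinone methide, which oxidises 7 to the tetronic acid;
   - quenching of the photocatalyst or the quinuclidine radical cation by the liberated phenols;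
   - only moderate anti selectivity.

   Fallback: drop the C–H benzylation and build the carbinol on the regioisomeric (C9'-carbonyl) lactone. Add the benzyl radical from 5 (Giese addition) to the appropriate enantiomer of 5-menthyloxy-2(5H)-furanone made from furfural. Then α-hydroxylate the enolate, benzylate the α-hydroxy lactone dianion with 5 anti to the C8 benzyl, and finish with LiAlH4 and TBAF.
2. Step 4. Risk: ring bromination para to OMe competes with the benzylic chain. Fallback: make 5 by a polar route from catechol: mono-O-methylation, para-bromination to 4-bromoguaiacol, silylation, Br/Li exchange with paraformaldehyde, then Appel bromination.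
3. Step 5. Risks: moderate yield from O-alkylation, bis-alkylation or β-elimination of the dianion. Fallback: form the C7–C8 bond by a Mukaiyama–Michael-type 1,6-addition instead: the O-TMS silyl ketene acetal of 6 adds to the p-quinone methide released from 5 with fluoride, anti to the OSiMe3 group, giving the same trans product.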